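## The problem

Compound 17 is a biflavonoid in which C3 of a 5,7,4'-trihydroxyflavanone (benzo ring A, pyranone ring C, 2-aryl ring B) is bonded directly to ring E, a phenol that is also the 2-aryl group of a 5,7-dihydroxyflavone (rings D and F); the bond lies ortho to the ring E hydroxyl group and meta to the chromone. The skeleton is therefore a 1,2-diarylethanone (ring A–C4(=O)–C3–ring E) whose C3 is also tied to the benzylic, oxygen-bearing C2. There are two stereocentres, C2 (R) and C3 (S), trans on ring C. C3 is α to the ketone and benzylic to ring E, so it epimerises easily and should settle trans to whatever C2 dictates, whereas C2 has no such helper and must be set absolutely. Both centres are lost together if ring C opens by retro-oxa-Michael reaction to the α-aryl-2'-hydroxychalcone, which base and hot acid both promote. The six phenols must therefore be freed at the end under near-neutral conditions, and the chromone C2=C3 bond and the benzylic C2–O1 bond limit the reductions that can be used. The feature that opens the chosen route is that C2 is a methine benzylic to ring B and attached to O1 of ring A, while C3 sits between the C4 carbonyl and ring E. Read backwards, C3 is a carbene carbon with an acceptor and a donor substituent, and C2–H is a C–H bond of a benzyl ether on the ring A oxygen.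

## Retrosynthesis

**Protecting groups (17 ⇐ 16 ⇐ 15).** The six hydroxyl groups of 17 are traced back to the benzyl-type ethers of 16 (seven O–CH2 bonds) and, one step earlier, to the ring E silyl ether of 15 (one O–Si bond). Benzyl-type groups are preferred to methyl ethers because they leave under hydrogen and Pd/C at neutral pH. Cleaving aryl methyl ethers would need BBr3 and would expose ring C to a strong Lewis acid and HBr. The simplification is only in functional groups, but it fixes what the key step must tolerate: benzylic ethers, a chromone and an aryl silyl ether. The forward steps must not touch C2, so the desilylation is buffered and the debenzylation is reductive.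

**Key cut (15 ⇐ 13).** Ring C is opened at C2–C3. The neighbouring cuts are weaker. O1–C2 leads to an oxa-Michael closure that is reversible at the new stereocentre. C3–C4 requires C2 to be made beforehand in enantiopure form. C3–ring E would mean arylating a flavanone enolate under base. Only the C2–C3 cut creates C2 in an irreversible C–C bond formation from a precursor without any stereocentre. That precursor is the α-aryl-α-diazoketone 13, in which C3 is the diazo carbon and C2 is the CH2 of a 4-(benzyloxy)benzyl ether on ring A. Two features of 13 follow from the forward step: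

- Both ortho oxygens of ring A carry the same benzylic group, so insertion into either gives 15 and no methyl or plain benzyl ether competes.
- The ring E oxygen is in a 1,5-relationship to the carbene carbon and is silylated, so the otherwise favoured five-membered insertion finds no C–H bond.

The forward reaction must prefer C–H insertion to oxonium ylide formation and must select one enantiotopic hydrogen. The kinetic cis isomer 14 is converted into 15 by epimerisation at C3.

**Diazo group (13 ⇐ 12).** The C3=N2 unit is taken back to the methylene group of deoxybenzoin 12. This removes the only energetic function and leaves a stable ketone. The CH2 lies between a ketone and ring E and is the only enolisable position, so a Regitz diazo transfer with an amidine base is all that is asked.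

**Joining the halves (12 ⇐ 5 + 11).** The C3–ring E bond of 12 is cut, giving methyl ketone 5 and aryl bromide 11. The alternative cut at C4–ring A (acylation of a phloroglucinol ether by an arylacetic acid) needs Lewis acids that benzylic ethers do not survive, and would need a ring E acetic acid that already carries the chromone. The chosen cut divides the molecule into two halves of similar size: 5 holds ring A and the future ring B, and 11 holds rings D, F and E. The forward reaction is a palladium-catalysed mono-arylation of a methyl ketone with an ortho-silyloxy aryl bromide, using a base mild enough for the silyl ether.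

**Chromone (11 ⇐ 10 ⇐ 8 ⇐ 6 + 7).** After removal of the silyl group (10), ring F is opened at O1–C2 and its C2=C3 unsaturation is taken back to chalcone 8. Cutting the enone Cα=Cβ bond of 8 gives acetophenone 6 and aldehyde 7. The bromine that marks the future C3–ring E bond is already present in 7, ortho to the hydroxyl group, so no aromatic substitution on ring E is needed. The silyl group is introduced only after the basic condensation and the hot iodine step, neither of which it would survive.

**Ring A ketone (5 ⇐ 4 ⇐ 3 ⇐ 1 + 2).** The three aryl ether C–O bonds are cut one at a time, which leads through bis-ether 4 and mono-ether 3 to phloroacetophenone 1 and three portions of chloride 2. The 4-(benzyloxy)benzyl group serves twice: two copies protect O5 and O7, and the third becomes C2 and ring B with its oxygen already benzylated. The three hydroxyl groups of 1 react in a fixed order: the free para one first, then one of the two ortho ones, and last the remaining ortho one, which is held in a hydrogen bond to the carbonyl oxygen. Each ether is therefore made with one equivalent of 2 under the mildest conditions that its hydroxyl group needs. This staging keeps the electron-rich benzylic chloride from meeting a polyphenoxide in large excess under forcing conditions, where C-alkylation of the phloroglucinol ring would compete.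

## Roads not taken

**Alternative 1:** The cut is made at C3–C4 and O1–C2 together. A chiral phosphoric acid would ionise the salicylaldehyde dimethyl acetal A1 by loss of methanol. The resulting methoxy-substituted heterodiene would add across the E-stilbene A2 to give the 4-methoxyflavan A3.

- Merits: ring C, two bonds and the trans relationship of C2 and C3 (from the E-alkene) arise in one convergent, diazo-free step. In this respect the road is better than the chosen one, which forms a single bond.
- Weak points: C4 emerges as a methyl ether and must be oxidised to the ketone beside a second benzylic ether C–H at C2. Both alkene carbons of A2 carry donor-substituted aryl groups, so the orientation of the addition is not secured. The chromone is absent and would have to be grown from the aryl bromide of A3 over several steps on a molecule that already holds the sensitive stereocentres. Six methyl ethers remain for BBr3.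
- Comparison: against the higher convergence, the chosen plan sets the correct oxidation level at C4 from the start, a complete skeleton before any stereocentre exists, no regiochemical question, and two mild steps after the key step.

**Alternative 2:** The cut is C3–C4. Fluoride would remove the silyl group of aldehyde A4 and the phenoxide would expel the benzylic halide, giving a ring E ortho-quinone methide with C3 as its exocyclic carbon. A triazolylidene carbene would turn the ring A aldehyde into an acyl anion equivalent that adds to C3, closing ring C to chromanone A5.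

- Merits: C4 is formed directly as the ketone, the ring E phenol is freed in the same step, and no metal or diazo compound is needed. On these points the road is at least as good as the chosen one.
- Weak points: C2 must already be present in A4 as an enantiopure benzylic aryl ether, which moves the stereochemical problem into a longer precursor synthesis. The quinone methide has a hydrogen at C2 and can tautomerise to a vinylphenol instead of being trapped. The aldehyde is flanked by two ortho substituents, which slows formation of the acyl anion equivalent. The bromide of A5 must still be turned into the chromone on a base-sensitive flavanone, and three methyl ethers remain.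
- Comparison: the chosen plan creates C2 in the key step from an achiral precursor and carries the finished chromone through it.

**Alternative 3:** The cut is O1–C2. A cinchona-derived thiourea base would add the ring A phenol of the α-aryl chalcone A6 to its β-carbon and protonate C3, giving the hexamethyl ether A7.

- Merits: this is the shortest road. A6 would come from one condensation of a deoxybenzoin with an aromatic aldehyde, the closure mimics the biosynthesis, and neither a diazo compound nor rhodium is needed. If it delivered high enantiomeric purity it would be more economical than the chosen plan.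
- Weak points: the oxa-Michael closure is reversible under the base that catalyses it, so the C2 configuration can drain away through the chalcone. The α-aryl group makes the acceptor trisubstituted and twisted, and enantioselective closures of this kind normally rely on an extra activating group at the α-carbon. Six methyl ethers would have to be cleaved with BBr3 on the product.
- Comparison: the chosen plan sets an irreversible C–C bond formation and a neutral endgame against this, and accepts more steps, a diazo intermediate and a rhodium catalyst in return.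

Key step: step 9

Assumption: acetophenone 6 is taken as a catalogue compound; it is otherwise the known product of twofold benzylation of 1 with benzyl bromide and K2CO3.

## Route

Step 1
Reactants: 1 1-(2,4,6-trihydroxyphenyl)ethanone; 2 4-(benzyloxy)benzyl chloride
Product: 3 1-(4-{[4-(benzyloxy)benzyl]oxy}-2,6-dihydroxyphenyl)ethanone
Conditions: 2 (1.0 equiv), K2CO3 (1.0 equiv), DMF, rt
Reagents that add atoms: none
Why: Williamson ether synthesis: one equivalent of base ionises the most acidic hydroxyl group, the one para to the acetyl group and not tied up in a hydrogen bond to the carbonyl oxygen, and its phenoxide displaces chloride from 2. Any over-alkylation gives 4, the product of the next step, so it costs no material.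

Step 2
Reactants: 3 1-(4-{[4-(benzyloxy)benzyl]oxy}-2,6-dihydroxyphenyl)ethanone; 2 4-(benzyloxy)benzyl chloride
Product: 4 1-(2,4-bis{[4-(benzyloxy)benzyl]oxy}-6-hydroxyphenyl)ethanone
Conditions: 2 (1.05 equiv), K2CO3, KI (cat.), acetone, reflux
Reagents that add atoms: none
Why: Williamson ether synthesis on one of the two equivalent ortho hydroxyl groups; the remaining one stays chelated to the carbonyl oxygen and reacts much more slowly in acetone, which is the usual way to stop phloroacetophenone ethers at the 2,4-stage.

Step 3
Reactants: 4 1-(2,4-bis{[4-(benzyloxy)benzyl]oxy}-6-hydroxyphenyl)ethanone; 2 4-(benzyloxy)benzyl chloride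
Product: 5 1-(2,4,6-tris{[4-(benzyloxy)benzyl]oxy}phenyl)ethanone
Conditions: 2 (1.3 equiv), K2CO3, KI (cat.), DMF, 70 °C
Reagents that add atoms: none
Why: Williamson ether synthesis on the chelated phenol, which needs the polar aprotic solvent, heat and iodide catalysis (Finkelstein exchange to the benzylic iodide); the ring already carries two ether groups, so C-alkylation is sterically disfavoured.

Step 4
Reactants: 6 1-[2,4-bis(benzyloxy)-6-hydroxyphenyl]ethanone; 7 3-bromo-4-hydroxybenzaldehyde
Product: 8 (E)-1-[2,4-bis(benzyloxy)-6-hydroxyphenyl]-3-(3-bromo-4-hydroxyphenyl)prop-2-en-1-one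
Conditions: KOH (50% aq.), EtOH, rt; then HCl (aq.)
Reagents that add atoms: none
Why: Claisen–Schmidt condensation: the enolate of 6 adds to aldehyde 7 and the aldol loses water to the conjugated E-enone (thermodynamic geometry); concentrated KOH is used because 7 reacts as its less electrophilic phenoxide, a known but slow variant.

Step 5
Reactants: 8 (E)-1-[2,4-bis(benzyloxy)-6-hydroxyphenyl]-3-(3-bromo-4-hydroxyphenyl)prop-2-en-1-one
Product: 10 5,7-bis(benzyloxy)-2-(3-bromo-4-hydroxyphenyl)-4H-chromen-4-one, via flavanone 9 (not isolated)
Conditions: I2 (10 mol%), DMSO, 120 °C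
Reagents that add atoms: none
Why: Iodine-catalysed oxidative cyclisation of a 2'-hydroxychalcone: oxa-Michael closure gives flavanone 9, iodination α to the ketone and loss of HI give the chromone, and DMSO reoxidises HI to I2; benzyl ethers and the aryl bromide are inert.

Step 6
Reactants: 10 5,7-bis(benzyloxy)-2-(3-bromo-4-hydroxyphenyl)-4H-chromen-4-one
Product: 11 5,7-bis(benzyloxy)-2-{3-bromo-4-[(triisopropylsilyl)oxy]phenyl}-4H-chromen-4-one
Conditions: iPr3SiCl, imidazole, DMF, rt
Reagents that add atoms: chlorotriisopropylsilane, CC(C)[Si](Cl)(C(C)C)C(C)C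
Why: Silylation of the only free hydroxyl group, an acidic ortho-bromophenol; the triisopropylsilyl group has no C–H bond next to oxygen and is the aryl silyl ether most resistant to the mildly basic steps that follow.

Step 7
Reactants: 5 1-(2,4,6-tris{[4-(benzyloxy)benzyl]oxy}phenyl)ethanone; 11 5,7-bis(benzyloxy)-2-{3-bromo-4-[(triisopropylsilyl)oxy]phenyl}-4H-chromen-4-one
Product: 12 2-{5-[5,7-bis(benzyloxy)-4-oxo-4H-chromen-2-yl]-2-[(triisopropylsilyl)oxy]phenyl}-1-(2,4,6-tris{[4-(benzyloxy)benzyl]oxy}phenyl)ethanone
Conditions: Pd(OAc)2 (3 mol%), XPhos (6 mol%), K3PO4, toluene, 90 °C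
Reagents that add atoms: none
Why: Palladium-catalysed α-arylation of a ketone (Buchwald–Hartwig type): zerovalent palladium inserts into the C–Br bond of 11, the enolate of 5 (α-hydrogens only on the methyl group) replaces bromide, and reductive elimination from the bulky biarylphosphine complex gives the mono-arylated ketone. K3PO4 in toluene is weak and non-nucleophilic enough to spare the aryl silyl ether and the chromone.

Step 8
Reactants: 12 2-{5-[5,7-bis(benzyloxy)-4-oxo-4H-chromen-2-yl]-2-[(triisopropylsilyl)oxy]phenyl}-1-(2,4,6-tris{[4-(benzyloxy)benzyl]oxy}phenyl)ethanone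
Product: 13 2-{5-[5,7-bis(benzyloxy)-4-oxo-4H-chromen-2-yl]-2-[(triisopropylsilyl)oxy]phenyl}-2-diazo-1-(2,4,6-tris{[4-(benzyloxy)benzyl]oxy}phenyl)ethanone
Conditions: 4-acetamidobenzenesulfonyl azide, DBU, MeCN/CH2Cl2, 0 °C → rt
Reagents that add atoms: 4-acetamidobenzenesulfonyl azide, CC(=O)Nc1ccc(S(=O)(=O)N=[N+]=[N-])cc1
Why: Regitz diazo transfer: DBU forms the enolate of the benzyl ketone, which attacks the terminal nitrogen of the sulfonyl azide, and the triazene collapses to the α-aryl-α-diazoketone and the sulfonamide; deoxybenzoins are standard substrates and 12 has a single enolisable position.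

Step 9
Reactants: 13 2-{5-[5,7-bis(benzyloxy)-4-oxo-4H-chromen-2-yl]-2-[(triisopropylsilyl)oxy]phenyl}-2-diazo-1-(2,4,6-tris{[4-(benzyloxy)benzyl]oxy}phenyl)ethanone
Product: 15 (2R,3S)-2-[4-(benzyloxy)phenyl]-5,7-bis{[4-(benzyloxy)benzyl]oxy}-3-{5-[5,7-bis(benzyloxy)-4-oxo-4H-chromen-2-yl]-2-[(triisopropylsilyl)oxy]phenyl}chroman-4-one, via cis-flavanone 14 (not isolated)
Conditions: Rh2(S-PTTL)4 (1 mol%), toluene, −40 °C → rt, slow addition of 13; then Et3N (0.5 equiv), rt
Reagents that add atoms: none
Why: Rh2(S-PTTL)4, dirhodium tetrakis[N-phthaloyl-(S)-tert-leucinate], expels dinitrogen from 13 and gives a divalent rhodium carbene at C3 flanked by the ketone (acceptor) and ring E (donor); such carbenes insert into C–H bonds through a concerted, asynchronous three-centre transition state with hydride-transfer character, which favours a C–H bond that is both benzylic to a 4-alkoxyphenyl ring and α to oxygen. The closest known reaction type is the divalent rhodium carboxylate-catalysed intramolecular C–H insertion of α-diazoketones and aryldiazoacetates next to an aryl ether oxygen, which gives chroman-4-ones and 2-aryl-2,3-dihydrobenzofurans enantioselectively. Ring C closes by 1,6-insertion: C3 and the ether CH2 are joined through a six-membered transition state that contains C4, C4a, C8a and O1. C2 is set by the catalyst, whose four N-phthaloyl-tert-leucinate ligands let only one of the two enantiotopic benzylic hydrogens reach the carbene; the sense of induction has to be confirmed, and the mirror-image catalyst Rh2(R-PTTL)4 serves if it is opposite. C3 is expected to form kinetically as the cis isomer 14 or as a cis/trans mixture and is then controlled by C2: triethylamine enolises the α-aryl ketone and reprotonation gives the diequatorial trans isomer 15. Chemoselectivity for insertion over attack of the ether oxygen on the carbene (five-membered oxonium ylide, then benzyl shift) rests on the low nucleophilicity of an aryl ether oxygen conjugated with the ortho acyl group, the tempered electrophilicity of the aryl-substituted carbene, the bulky carboxylate ligands and the non-polar solvent. Site selectivity is built into 13: the two ortho ethers of ring A are identical, so either insertion gives 15, and the ring E oxygen, the only other one within reach, carries a silyl group with no activated C–H bond.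

Step 10
Reactants: 15 (2R,3S)-2-[4-(benzyloxy)phenyl]-5,7-bis{[4-(benzyloxy)benzyl]oxy}-3-{5-[5,7-bis(benzyloxy)-4-oxo-4H-chromen-2-yl]-2-[(triisopropylsilyl)oxy]phenyl}chroman-4-one
Product: 16 (2R,3S)-2-[4-(benzyloxy)phenyl]-5,7-bis{[4-(benzyloxy)benzyl]oxy}-3-{5-[5,7-bis(benzyloxy)-4-oxo-4H-chromen-2-yl]-2-hydroxyphenyl}chroman-4-one
Conditions: Bu4NF, AcOH (1:1), THF, 0 °C
Reagents that add atoms: none
Why: Fluoride cleaves the Si–O bond of the aryl silyl ether; acetic acid buffers fluoride and the phenoxide so that C3 is not deprotonated and ring C does not open, and benzyl-type ethers are inert.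

Step 11
Reactants: 16 (2R,3S)-2-[4-(benzyloxy)phenyl]-5,7-bis{[4-(benzyloxy)benzyl]oxy}-3-{5-[5,7-bis(benzyloxy)-4-oxo-4H-chromen-2-yl]-2-hydroxyphenyl}chroman-4-one
Product: 17 (2R,3S)-5,7-dihydroxy-3-[2-hydroxy-5-(5,7-dihydroxy-4-oxo-4H-chromen-2-yl)phenyl]-2-(4-hydroxyphenyl)chroman-4-one
Conditions: H2 (1 atm), Pd/C (10%), THF/MeOH, rt
Reagents that add atoms: none
Why: Catalytic hydrogenolysis of benzylic C–O bonds removes the three benzyl ethers and the two 4-(benzyloxy)benzyl ethers (each cleaved at both benzylic positions) at neutral pH, which leaves C2 and C3 untouched; the reaction is stopped at complete debenzylation, before the slower hydrogenolysis of the C2–O1 bond or reduction of the chromone.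

## Compound list

1 | 1-(2,4,6-trihydroxyphenyl)ethanone | CC(=O)c1c(O)cc(O)cc1O | starting material
2 | 4-(benzyloxy)benzyl chloride | ClCc1ccc(OCc2ccccc2)cc1 | starting material
3 | 1-(4-{[4-(benzyloxy)benzyl]oxy}-2,6-dihydroxyphenyl)ethanone | CC(=O)c1c(O)cc(OCc2ccc(OCc3ccccc3)cc2)cc1O | intermediate
4 | 1-(2,4-bis{[4-(benzyloxy)benzyl]oxy}-6-hydroxyphenyl)ethanone | CC(=O)c1c(O)cc(OCc2ccc(OCc3ccccc3)cc2)cc1OCc1ccc(OCc2ccccc2)cc1 | intermediate
5 | 1-(2,4,6-tris{[4-(benzyloxy)benzyl]oxy}phenyl)ethanone | CC(=O)c1c(OCc2ccc(OCc3ccccc3)cc2)cc(OCc2ccc(OCc3ccccc3)cc2)cc1OCc1ccc(OCc2ccccc2)cc1 | intermediate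
6 | 1-[2,4-bis(benzyloxy)-6-hydroxyphenyl]ethanone | CC(=O)c1c(O)cc(OCc2ccccc2)cc1OCc1ccccc1 | starting material
7 | 3-bromo-4-hydroxybenzaldehyde | O=Cc1ccc(O)c(Br)c1 | starting material
8 | (E)-1-[2,4-bis(benzyloxy)-6-hydroxyphenyl]-3-(3-bromo-4-hydroxyphenyl)prop-2-en-1-one | O=C(/C=C/c1ccc(O)c(Br)c1)c1c(O)cc(OCc2ccccc2)cc1OCc1ccccc1 | intermediate
9 | racemic 5,7-bis(benzyloxy)-2-(3-bromo-4-hydroxyphenyl)chroman-4-one (formed in the flask in step 5) | O=C1CC(c2ccc(O)c(Br)c2)Oc2cc(OCc3ccccc3)cc(OCc3ccccc3)c21 | intermediate
10 | 5,7-bis(benzyloxy)-2-(3-bromo-4-hydroxyphenyl)-4H-chromen-4-one | O=c1cc(-c2ccc(O)c(Br)c2)oc2cc(OCc3ccccc3)cc(OCc3ccccc3)c12 | intermediate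
11 | 5,7-bis(benzyloxy)-2-{3-bromo-4-[(triisopropylsilyl)oxy]phenyl}-4H-chromen-4-one | O=c1cc(-c2ccc(O[Si](C(C)C)(C(C)C)C(C)C)c(Br)c2)oc2cc(OCc3ccccc3)cc(OCc3ccccc3)c12 | intermediate
12 | 2-{5-[5,7-bis(benzyloxy)-4-oxo-4H-chromen-2-yl]-2-[(triisopropylsilyl)oxy]phenyl}-1-(2,4,6-tris{[4-(benzyloxy)benzyl]oxy}phenyl)ethanone | O=C(Cc1cc(-c2cc(=O)c3c(OCc4ccccc4)cc(OCc4ccccc4)cc3o2)ccc1O[Si](C(C)C)(C(C)C)C(C)C)c1c(OCc2ccc(OCc3ccccc3)cc2)cc(OCc2ccc(OCc3ccccc3)cc2)cc1OCc1ccc(OCc2ccccc2)cc1 | intermediate
13 | 2-{5-[5,7-bis(benzyloxy)-4-oxo-4H-chromen-2-yl]-2-[(triisopropylsilyl)oxy]phenyl}-2-diazo-1-(2,4,6-tris{[4-(benzyloxy)benzyl]oxy}phenyl)ethanone | [N-]=[N+]=C(C(=O)c1c(OCc2ccc(OCc3ccccc3)cc2)cc(OCc2ccc(OCc3ccccc3)cc2)cc1OCc1ccc(OCc2ccccc2)cc1)c1cc(-c2cc(=O)c3c(OCc4ccccc4)cc(OCc4ccccc4)cc3o2)ccc1O[Si](C(C)C)(C(C)C)C(C)C | intermediate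
14 | (2R,3R)-2-[4-(benzyloxy)phenyl]-5,7-bis{[4-(benzyloxy)benzyl]oxy}-3-{5-[5,7-bis(benzyloxy)-4-oxo-4H-chromen-2-yl]-2-[(triisopropylsilyl)oxy]phenyl}chroman-4-one (2,3-cis; formed in the flask in step 9) | O=C1c2c(OCc3ccc(OCc4ccccc4)cc3)cc(OCc3ccc(OCc4ccccc4)cc3)cc2O[C@@H](c2ccc(OCc3ccccc3)cc2)[C@H]1c1cc(-c2cc(=O)c3c(OCc4ccccc4)cc(OCc4ccccc4)cc3o2)ccc1O[Si](C(C)C)(C(C)C)C(C)C | intermediate
15 | (2R,3S)-2-[4-(benzyloxy)phenyl]-5,7-bis{[4-(benzyloxy)benzyl]oxy}-3-{5-[5,7-bis(benzyloxy)-4-oxo-4H-chromen-2-yl]-2-[(triisopropylsilyl)oxy]phenyl}chroman-4-one (2,3-trans) | O=C1c2c(OCc3ccc(OCc4ccccc4)cc3)cc(OCc3ccc(OCc4ccccc4)cc3)cc2O[C@@H](c2ccc(OCc3ccccc3)cc2)[C@@H]1c1cc(-c2cc(=O)c3c(OCc4ccccc4)cc(OCc4ccccc4)cc3o2)ccc1O[Si](C(C)C)(C(C)C)C(C)C | intermediate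
16 | (2R,3S)-2-[4-(benzyloxy)phenyl]-5,7-bis{[4-(benzyloxy)benzyl]oxy}-3-{5-[5,7-bis(benzyloxy)-4-oxo-4H-chromen-2-yl]-2-hydroxyphenyl}chroman-4-one | O=C1c2c(OCc3ccc(OCc4ccccc4)cc3)cc(OCc3ccc(OCc4ccccc4)cc3)cc2O[C@@H](c2ccc(OCc3ccccc3)cc2)[C@@H]1c1cc(-c2cc(=O)c3c(OCc4ccccc4)cc(OCc4ccccc4)cc3o2)ccc1O | intermediate
17 | (2R,3S)-5,7-dihydroxy-3-[2-hydroxy-5-(5,7-dihydroxy-4-oxo-4H-chromen-2-yl)phenyl]-2-(4-hydroxyphenyl)chroman-4-one | O=C1c2c(O)cc(O)cc2O[C@@H](c2ccc(O)cc2)[C@@H]1c1cc(-c2cc(=O)c3c(O)cc(O)cc3o2)ccc1O | target

## Step count and risks

Total step count: 11. Longest linear sequence: 8 steps (steps 1 to 3 and 7 to 11, from 1 and 2); the branch through steps 4 to 6 is equally long.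

**Step 9 (key step).** Three things may go wrong.

- The ring A ether oxygen may attack the carbene instead of the C–H bond. The five-membered oxonium ylide then suffers a [1,2]-shift of the benzylic group, which diverts material to a 2,2-disubstituted benzofuran-3-one skeleton.
- The catalyst may discriminate poorly between the two enantiotopic benzylic hydrogens, or select the wrong one. The latter is answered by the mirror-image catalyst.
- During the triethylamine treatment ring C may open by retro-oxa-Michael reaction, which would erode the configuration at C2.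

The fallback gives up the catalytic asymmetric closure and sets out from 12. MgBr2·OEt2 in CH2Cl2/Et2O would cleave one of the two magnesium-chelated ortho ethers and give 2-{5-[5,7-bis(benzyloxy)-4-oxo-4H-chromen-2-yl]-2-[(triisopropylsilyl)oxy]phenyl}-1-(2-hydroxy-4,6-bis{[4-(benzyloxy)benzyl]oxy}phenyl)ethanone F1. Condensation of F1 with commercial 4-(benzyloxy)benzaldehyde (piperidinium acetate, toluene, removal of water) would close ring C by aldol condensation and oxa-Michael addition, the known route from 2'-hydroxydeoxybenzoins to 2,3-trans-2,3-diarylchroman-4-ones. The product would be the racemic trans-flavanone F2, a 1:1 mixture of 15 and its enantiomer. Preparative chromatography on a chiral stationary phase would bring the path back to the route at 15, at the cost of half the material.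

**Step 7.** Both partners are hindered (a 2,6-disubstituted aryl ketone and an ortho-silyloxy aryl bromide), so the coupling may stall. Phosphate at 90 °C may also slowly remove the silyl group from the electron-poor ring E phenol. The fallback changes the nucleophile and removes the base. It sets out from 5, which is converted with Me3SiOTf and Et3N into {[1-(2,4,6-tris{[4-(benzyloxy)benzyl]oxy}phenyl)ethenyl]oxy}trimethylsilane F3. F3 is coupled with 11 under Pd(OAc)2/P(t-Bu)3 with Bu3SnF in toluene (arylation through the tin enolate) and comes back to the route at 12.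

**Step 4.** Under KOH the aldehyde 7 is present as its phenoxide, a vinylogous carboxylate, so the aldol addition may be slow and incomplete. The fallback takes a protecting-group detour and sets out from 7. MOMCl and iPr2NEt give 3-bromo-4-(methoxymethoxy)benzaldehyde F4. Claisen–Schmidt condensation of F4 with 6 gives (E)-1-[2,4-bis(benzyloxy)-6-hydroxyphenyl]-3-[3-bromo-4-(methoxymethoxy)phenyl]prop-2-en-1-one F5. HCl in MeOH removes the acetal and returns to the route at 8.

**Step 11.** With seven benzylic ethers to cleave, over-reduction is the danger: hydrogenolysis of the benzylic C2–O1 bond of ring C (opening to a dihydrochalcone) or saturation of the chromone C2=C3 bond before the last ether has gone. The fallback is non-reductive and sets out from 16. BCl3 with pentamethylbenzene as cation scavenger in CH2Cl2 at −78 °C cleaves all benzylic ethers and arrives directly at 17; no new compound is made on the way (F0).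

## Further compounds

F1 | step 9 | 2-{5-[5,7-bis(benzyloxy)-4-oxo-4H-chromen-2-yl]-2-[(triisopropylsilyl)oxy]phenyl}-1-(2-hydroxy-4,6-bis{[4-(benzyloxy)benzyl]oxy}phenyl)ethanone | O=C(Cc1cc(-c2cc(=O)c3c(OCc4ccccc4)cc(OCc4ccccc4)cc3o2)ccc1O[Si](C(C)C)(C(C)C)C(C)C)c1c(O)cc(OCc2ccc(OCc3ccccc3)cc2)cc1OCc1ccc(OCc2ccccc2)cc1
F2 | step 9 | racemic 2,3-trans-flavanone, 1:1 mixture of 15 and its (2S,3R)-enantiomer | O=C1c2c(OCc3ccc(OCc4ccccc4)cc3)cc(OCc3ccc(OCc4ccccc4)cc3)cc2O[C@@H](c2ccc(OCc3ccccc3)cc2)[C@@H]1c1cc(-c2cc(=O)c3c(OCc4ccccc4)cc(OCc4ccccc4)cc3o2)ccc1O[Si](C(C)C)(C(C)C)C(C)C.O=C1c2c(OCc3ccc(OCc4ccccc4)cc3)cc(OCc3ccc(OCc4ccccc4)cc3)cc2O[C@H](c2ccc(OCc3ccccc3)cc2)[C@H]1c1cc(-c2cc(=O)c3c(OCc4ccccc4)cc(OCc4ccccc4)cc3o2)ccc1O[Si](C(C)C)(C(C)C)C(C)C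
F3 | step 7 | {[1-(2,4,6-tris{[4-(benzyloxy)benzyl]oxy}phenyl)ethenyl]oxy}trimethylsilane | C=C(O[Si](C)(C)C)c1c(OCc2ccc(OCc3ccccc3)cc2)cc(OCc2ccc(OCc3ccccc3)cc2)cc1OCc1ccc(OCc2ccccc2)cc1
F4 | step 4 | 3-bromo-4-(methoxymethoxy)benzaldehyde | COCOc1ccc(C=O)cc1Br
F5 | step 4 | (E)-1-[2,4-bis(benzyloxy)-6-hydroxyphenyl]-3-[3-bromo-4-(methoxymethoxy)phenyl]prop-2-en-1-one | COCOc1ccc(/C=C/C(=O)c2c(O)cc(OCc3ccccc3)cc2OCc2ccccc2)cc1Br
F0 | step 11 | none | none
A1 | alternative 1 | 2-(dimethoxymethyl)-3,5-dimethoxyphenol | COC(OC)c1c(O)cc(OC)cc1OC
A2 | alternative 1 | (E)-4-bromo-1-methoxy-2-[2-(4-methoxyphenyl)ethenyl]benzene | COc1ccc(/C=C/c2cc(Br)ccc2OC)cc1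
A3 | alternative 1 | 2,3-trans-3,4-trans-3-(5-bromo-2-methoxyphenyl)-4,5,7-trimethoxy-2-(4-methoxyphenyl)chromane (C2 and C3 arranged as in 17) | CO[C@H]1c2c(OC)cc(OC)cc2O[C@@H](c2ccc(OC)cc2)[C@@H]1c1cc(Br)ccc1OC
A4 | alternative 2 | 2-{[(1S)-2-bromo-2-{5-bromo-2-[(tert-butyldimethylsilyl)oxy]phenyl}-1-(4-methoxyphenyl)ethyl]oxy}-4,6-dimethoxybenzaldehyde (halide-bearing carbon as either epimer) | O=Cc1c(OC)cc(OC)cc1O[C@@H](c1ccc(OC)cc1)C(Br)c1cc(Br)ccc1O[Si](C)(C)C(C)(C)C
A5 | alternative 2 | (2R,3S)-3-(5-bromo-2-hydroxyphenyl)-5,7-dimethoxy-2-(4-methoxyphenyl)chroman-4-one | O=C1c2c(OC)cc(OC)cc2O[C@@H](c2ccc(OC)cc2)[C@@H]1c1cc(Br)ccc1O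
A6 | alternative 3 | (E)-2-[5-(5,7-dimethoxy-4-oxo-4H-chromen-2-yl)-2-methoxyphenyl]-1-(2-hydroxy-4,6-dimethoxyphenyl)-3-(4-methoxyphenyl)prop-2-en-1-one | COc1ccc(/C=C(\c2cc(-c3cc(=O)c4c(OC)cc(OC)cc4o3)ccc2OC)C(=O)c2c(O)cc(OC)cc2OC)cc1
A7 | alternative 3 | (2R,3S)-3-[5-(5,7-dimethoxy-4-oxo-4H-chromen-2-yl)-2-methoxyphenyl]-5,7-dimethoxy-2-(4-methoxyphenyl)chroman-4-one | O=C1c2c(OC)cc(OC)cc2O[C@@H](c2ccc(OC)cc2)[C@@H]1c1cc(-c2cc(=O)c3c(OC)cc(OC)cc3o2)ccc1OC
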